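I start from one ratio, the unzipping constant over the growth constant, in this flask:

    free monomer + initiator → living end + monomer in chains (k1 = 16 /M/s)
    free monomer + living end → monomer in chains + living end, rate k2*[living end]*[free monomer] (k2 = 10 /M/s)
    monomer in chains + living end → free monomer + living end, rate k3*[living end] as long as [monomer in chains] is above zero (k3 = 0.057 /s)
    pre-initiator → initiator (k4 = 0.010 /s)
    initiator + stray impurity → spent initiator (k5 = 3100 /M/s)
    protic impurity + free monomer → quenched substrate (k6 = 0.23 /M/s)

free monomer 0.020 M; protic impurity 10.0 mM; pre-initiator 0.24 mM; stray impurity 0.22 mM; time 25 min

- average number of monomer units in a chain (chains begun, living or dead) at 25 min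
- part of the free monomer that has reacted at 25 min

- the average divides the monomer in chains by the number of chains begun, living and dead together
- run time (flask): 25 min

Growth runs at 10 /M/s times living end times free monomer and unzipping at 0.057 /s times living end, so the living end cancels, and chains gain monomer while free monomer stands above 5.70 mM, the equilibrium monomer concentration. As a fraction of the free monomer charged, this level is 28.5%. The protic impurity can claim 50.0% of that charge, so I define the room for chains as the fraction left after subtracting both, 21.5%.

In the first instants, the pre-initiator releases initiator with a half-life of 1.2 min. Each initiator meets stray impurity at 0.682 /s and free monomer at 0.320 /s, so the impurity starts ahead. For the whole feed I take stray impurity at half its charge and free monomer after half the protic impurity has reacted. Then I reckon that 41.3% of the initiator begins chains, or 0.0991 mM.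

In the middle, the protic impurity keeps eating free monomer while chains fill. At the end, with free monomer taken at that level, the protic impurity decays pseudo-first-order with a time constant of 12.7 min, and the run lasts twice that. I leave out the protic impurity still unreacted at the end and commit to dp 43.4 and c 71.5%.

The forecast gives dp 47 and c 70%, saying “the protic impurity consumes nearly all of its 10 mM of monomer and the rest goes into chains”.

The simulation gives dp 44.7 and c 68.6%. After 25.0 min in this flask, monomer in chains holds 20.6% of the free monomer charged, against the room of 21.5%. With 0.040 M of protic impurity, 2.00 equiv, the neighbouring flask has a room of −128%, below zero. After 25.0 min its monomer in chains stands at 0%, its free monomer at 0.0537% and its quenched substrate at 99.9%. That flask gives dp 5.57 × 10⁻⁵ and c 99.9%, with 50% of its protic impurity still there.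

Its constants are invented.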